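**Plan**
Retrosynthesis: benzyl groups are put back on O5 and O7, then ring C is cut at three bonds at once, C4a–C4, C4–C3 and O1–C2.
Enabling feature: C4 is a one-carbon carbonyl unit between C4a of ring A and the C3=C2 pair that bears ring B, and O1 sits on C8a next to C4a. Ring C therefore splits into an o-iodophenol (ring A with O1), carbon monoxide (C4) and an arylacetylene (C3, C2, ring B).
Forward: ring A is bought as 5-bromovanillin and converted to the 1,2,3,5-tetraoxygenated pattern. The methyl group is moved to the central oxygen, CHO becomes O5 by Baeyer–Villiger oxidation, Br becomes the O1 hydroxyl, and the future C4a is iodinated.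
Ring B is bought with its alkyne. Ring C is the only ring that is built, in one palladium-catalysed operation, and hydrogenolysis ends the route.
The target has no stereocentre and no stereogenic double bond, so only regiochemistry needs control (5,7,8 against 5,6,7 pattern, flavone against aurone).

Key step: step 8

Remark on the chemistry: the enaminone formed during the key step is drawn as its E isomer. Its geometry is erased on ring closure and does not affect the product.

**Step 1**
Reactants: 1 5-bromovanillin (3-bromo-4-hydroxy-5-methoxybenzaldehyde)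
Product: 2 3-bromo-4,5-dihydroxybenzaldehyde
Conditions: AlCl3 (1.2 equiv), pyridine (4.5 equiv), CH2Cl2, reflux; then 2 M HCl
Reagents that add atoms: none
Why: Chelation-assisted aryl methyl ether cleavage, in which AlCl3 binds the phenoxide and the neighbouring methoxy oxygen and pyridine removes the activated methyl group by SN2 attack, leaving aldehyde and bromide untouched.

**Step 2**
Reactants: 2 3-bromo-4,5-dihydroxybenzaldehyde
Product: 3 3-bromo-5-hydroxy-4-methoxybenzaldehyde
Conditions: MeI (1.2 equiv), Li2CO3 (1.2 equiv), DMF, 40 °C
Reagents that add atoms: iodomethane, CI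
Why: Regioselective Williamson etherification, since the 4-OH (para to CHO, ortho to Br) is much the more acidic and the weak base should form only its phenoxide, so that MeI places the methyl group on the central oxygen.

**Step 3**
Reactants: 3 3-bromo-5-hydroxy-4-methoxybenzaldehyde; 4 benzyl bromide
Product: 5 3-(benzyloxy)-5-bromo-4-methoxybenzaldehyde
Conditions: BnBr (1.1 equiv), K2CO3, DMF, rt
Reagents that add atoms: benzyl bromide 4, BrCc1ccccc1
Why: Williamson etherification of the one remaining phenol, which installs the future 7-O-benzyl group.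

**Step 4**
Reactants: 5 3-(benzyloxy)-5-bromo-4-methoxybenzaldehyde
Product: 7 3-(benzyloxy)-5-bromo-4-methoxyphenol, via aryl formate 6 (not isolated)
Conditions: mCPBA (1.5 equiv), CH2Cl2, 0 °C to rt; aq. NaHCO3 wash; then K2CO3 (0.2 equiv), MeOH, rt
Reagents that add atoms: mCPBA (3-chloroperoxybenzoic acid), OOC(=O)c1cccc(Cl)c1
Why: Baeyer–Villiger oxidation, in which the alkoxy-rich aryl group migrates in preference to hydride in the Criegee adduct, as with other 3,4,5-trisubstituted alkoxybenzaldehydes, and base-catalysed methanolysis of formate 6 then frees the future O5 hydroxyl.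

**Step 5**
Reactants: 7 3-(benzyloxy)-5-bromo-4-methoxyphenol; 4 benzyl bromide
Product: 8 1,5-bis(benzyloxy)-3-bromo-2-methoxybenzene
Conditions: BnBr (1.1 equiv), K2CO3, DMF, rt
Reagents that add atoms: benzyl bromide 4, BrCc1ccccc1
Why: Williamson etherification of an unhindered phenol, which masks O5 so that it cannot later compete with O1 in the ring closure.

**Step 6**
Reactants: 8 1,5-bis(benzyloxy)-3-bromo-2-methoxybenzene
Product: 9 3,5-bis(benzyloxy)-2-methoxyphenol
Conditions: Pd2(dba)3 (2 mol %), tBuXPhos (8 mol %), KOH (3 equiv), 1,4-dioxane–H2O, 100 °C; then aq. HCl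
Reagents that add atoms: potassium hydroxide, [K+].[OH-]
Why: Palladium-catalysed hydroxylation of an aryl bromide (C–O cross-coupling with hydroxide), in which the bulky biaryl di-tert-butylphosphine promotes C–O reductive elimination and the aryl benzyl and methyl ethers are inert to hot aqueous KOH.

**Step 7**
Reactants: 9 3,5-bis(benzyloxy)-2-methoxyphenol
Product: 10 3,5-bis(benzyloxy)-2-iodo-6-methoxyphenol
Conditions: NIS (1.0 equiv), CH2Cl2, −20 to 0 °C, dark
Reagents that add atoms: N-iodosuccinimide, O=C1CCC(=O)N1I
Why: Electrophilic aromatic iodination, in which both free carbons of 9 are activated by three oxygens, but C6 lies between OH and one OBn while C4 is shielded by two OBn groups, and hydrogen bonding of the phenol to NIS in an apolar solvent should favour the ortho carbon, as is usual for 3,5-dialkoxyphenols.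

**Step 8**
Reactants: 10 3,5-bis(benzyloxy)-2-iodo-6-methoxyphenol; 11 5-ethynyl-1,2,3-trimethoxybenzene; 12 carbon monoxide
Product: 15 5,7-bis(benzyloxy)-8-methoxy-2-(3,4,5-trimethoxyphenyl)-4H-chromen-4-one, via o-hydroxyaryl ynone 13 (not isolated), via diethylamino enaminone 14 (not isolated)
Conditions: PdCl2(dppf) (5 mol %), CO (20 bar), 11 (1.5 equiv), Et2NH (solvent), 120 °C, autoclave, no copper salt
Reagents that add atoms: carbon monoxide 12, [C-]#[O+]; diethylamine, CCNCC (held only in intermediate 14 and released again on ring closure)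
Why: Zerovalent palladium, formed from PdCl2(dppf) in the amine, inserts into the C–I bond of 10, CO 12 inserts to give the aroylpalladium iodide, and the acetylide formed from 11 and Et2NH is transferred and reductively eliminated, which makes C4a–C4 and C4–C3 and gives ynone 13. Et2NH then adds in conjugate fashion to C2 of 13 to give enaminone 14, and the phenol oxygen on C8a displaces the amine at C2 by addition–elimination, which makes O1–C2. The closest known reaction type is the carbonylative Sonogashira coupling and annulation of o-iodophenols with terminal arylacetylenes in a secondary amine, which gives flavones directly. Ring C closes as a six-membered ring in a formal 6-endo-dig sense (strictly a 6-endo-trig addition–elimination on 14), and no stereocentre is formed. Three selectivities are needed: CO insertion before alkyne transfer (high CO pressure and the absence of copper hold back the direct coupling that would end in a benzofuran), flavone over aurone (in 14 the only electrophilic carbon within reach of the oxygen is C2), and the 5,7,8 over the 5,6,7 pattern (the only free hydroxyl of 10 lies between C–I and C–OMe, and the other oxygen ortho to iodine is benzylated).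

**Step 9**
Reactants: 15 5,7-bis(benzyloxy)-8-methoxy-2-(3,4,5-trimethoxyphenyl)-4H-chromen-4-one
Product: 16 3',4',5'-trimethoxywogonin (5,7-dihydroxy-8-methoxy-2-(3,4,5-trimethoxyphenyl)-4H-chromen-4-one)
Conditions: H2 (1 atm), 10% Pd/C, THF–MeOH, rt
Reagents that add atoms: none
Why: Catalytic hydrogenolysis of the two aryl benzyl ethers, under which the four methyl ethers and the vinylogous-ester C2–C3 double bond of the flavone should remain intact at 1 atm and room temperature.

**Compound list**
1 | 5-bromovanillin | COc1cc(C=O)cc(Br)c1O | starting material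
2 | 3-bromo-4,5-dihydroxybenzaldehyde | O=Cc1cc(O)c(O)c(Br)c1 | intermediate
3 | 3-bromo-5-hydroxy-4-methoxybenzaldehyde | COc1c(O)cc(C=O)cc1Br | intermediate
4 | benzyl bromide | BrCc1ccccc1 | starting material
5 | 3-(benzyloxy)-5-bromo-4-methoxybenzaldehyde | COc1c(Br)cc(C=O)cc1OCc1ccccc1 | intermediate
6 | 3-(benzyloxy)-5-bromo-4-methoxyphenyl formate | COc1c(Br)cc(OC=O)cc1OCc1ccccc1 | intermediate
7 | 3-(benzyloxy)-5-bromo-4-methoxyphenol | COc1c(Br)cc(O)cc1OCc1ccccc1 | intermediate
8 | 1,5-bis(benzyloxy)-3-bromo-2-methoxybenzene | COc1c(Br)cc(OCc2ccccc2)cc1OCc1ccccc1 | intermediate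
9 | 3,5-bis(benzyloxy)-2-methoxyphenol | COc1c(O)cc(OCc2ccccc2)cc1OCc1ccccc1 | intermediate
10 | 3,5-bis(benzyloxy)-2-iodo-6-methoxyphenol | COc1c(O)c(I)c(OCc2ccccc2)cc1OCc1ccccc1 | intermediate
11 | 5-ethynyl-1,2,3-trimethoxybenzene | C#Cc1cc(OC)c(OC)c(OC)c1 | starting material
12 | carbon monoxide | [C-]#[O+] | starting material
13 | 1-[4,6-bis(benzyloxy)-2-hydroxy-3-methoxyphenyl]-3-(3,4,5-trimethoxyphenyl)prop-2-yn-1-one | COc1cc(C#CC(=O)c2c(O)c(OC)c(OCc3ccccc3)cc2OCc2ccccc2)cc(OC)c1OC | intermediate
14 | (E)-1-[4,6-bis(benzyloxy)-2-hydroxy-3-methoxyphenyl]-3-(diethylamino)-3-(3,4,5-trimethoxyphenyl)prop-2-en-1-one | CCN(CC)/C(=C/C(=O)c1c(O)c(OC)c(OCc2ccccc2)cc1OCc1ccccc1)c1cc(OC)c(OC)c(OC)c1 | intermediate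
15 | 5,7-bis(benzyloxy)-8-methoxy-2-(3,4,5-trimethoxyphenyl)-4H-chromen-4-one | COc1cc(-c2cc(=O)c3c(OCc4ccccc4)cc(OCc4ccccc4)c(OC)c3o2)cc(OC)c1OC | intermediate
16 | 3',4',5'-trimethoxywogonin | COc1cc(-c2cc(=O)c3c(O)cc(O)c(OC)c3o2)cc(OC)c1OC | target

**Totals**
Total step count: 9. Longest linear sequence: 9 steps (1 to 16). Compounds 4, 11 and 12 are bought and enter directly.

**The three steps most likely to fail**

Step 8 (carbonylative annulation). The C–I bond of 10 is electron-rich and flanked on both sides, so oxidative addition may be slow. Two processes could then take over: capture of the aroylpalladium species by Et2NH (aminocarbonylation), or alkyne transfer before CO insertion followed by 5-endo closure.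

The fallback sets out from 10 and 11 and comes back at 13. C4 is delivered as a carbamoyl carbon, and both C–C bonds are made by organolithium acylation instead of catalysis.
- Alkyne 11 is deprotonated with n-BuLi (THF, −78 °C) to lithium (3,4,5-trimethoxyphenyl)acetylide F1.
- F1 is acylated with N-methoxy-N-methylcarbamoyl chloride to the alkynyl Weinreb amide N-methoxy-N-methyl-3-(3,4,5-trimethoxyphenyl)prop-2-ynamide F2.
- Iodophenol 10 is treated with n-BuLi (2.1 equiv, THF, −78 °C), which deprotonates the hydroxyl and exchanges iodine for lithium to give lithium 3,5-bis(benzyloxy)-2-lithio-6-methoxyphenoxide F3.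
- F3 is acylated by F2, and aqueous NH4Cl releases ynone 13, which is now isolated.
- Warming 13 in Et2NH–EtOH should close ring C through 14 to 15, as in the second half of step 8.

Step 7 (iodination). Substitution may go para to the hydroxyl, at the carbon between the two benzyloxy groups, or run on to double iodination, because both free positions are activated by three oxygens.

The fallback sets out from 9 and comes back at 10. Directed ortho-metalation replaces electrophilic substitution.
- Phenol 9 is converted with MOMCl and iPr2NEt (CH2Cl2, 0 °C) into 1,5-bis(benzyloxy)-2-methoxy-3-(methoxymethoxy)benzene F4.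
- n-BuLi (THF, −20 to 0 °C) is guided by the chelating acetal to the carbon between OMOM and OBn and gives [4,6-bis(benzyloxy)-3-methoxy-2-(methoxymethoxy)phenyl]lithium F5.
- Quenching with I2 gives 1,5-bis(benzyloxy)-2-iodo-4-methoxy-3-(methoxymethoxy)benzene F6.
- HCl in MeOH (40 °C) removes the acetal to give 10.

Step 6 (hydroxylation). C–O reductive elimination next to the ortho methoxy group may be slow. Hydrodebromination, or coupling of the newly formed phenoxide with unreacted bromide to a diaryl ether, could then compete.

The fallback sets out from 8 and comes back at 9. The oxygen is brought in by oxidation of a C–B bond.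
- Miyaura borylation of 8 (B2pin2, PdCl2(dppf), KOAc, 1,4-dioxane, 90 °C) gives 2-[3,5-bis(benzyloxy)-2-methoxyphenyl]-4,4,5,5-tetramethyl-1,3,2-dioxaborolane F7.
- H2O2 and NaOH (THF, 0 °C) convert F7 into 9 by 1,2-shift of the aryl group from boron to oxygen.

**Further compounds**
F1 | step 8 | lithium (3,4,5-trimethoxyphenyl)acetylide | [Li]C#Cc1cc(OC)c(OC)c(OC)c1
F2 | step 8 | N-methoxy-N-methyl-3-(3,4,5-trimethoxyphenyl)prop-2-ynamide | CON(C)C(=O)C#Cc1cc(OC)c(OC)c(OC)c1
F3 | step 8 | lithium 3,5-bis(benzyloxy)-2-lithio-6-methoxyphenoxide | COc1c(O[Li])c([Li])c(OCc2ccccc2)cc1OCc1ccccc1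
F4 | step 7 | 1,5-bis(benzyloxy)-2-methoxy-3-(methoxymethoxy)benzene | COCOc1cc(OCc2ccccc2)cc(OCc2ccccc2)c1OC
F5 | step 7 | [4,6-bis(benzyloxy)-3-methoxy-2-(methoxymethoxy)phenyl]lithium | COCOc1c([Li])c(OCc2ccccc2)cc(OCc2ccccc2)c1OC
F6 | step 7 | 1,5-bis(benzyloxy)-2-iodo-4-methoxy-3-(methoxymethoxy)benzene | COCOc1c(I)c(OCc2ccccc2)cc(OCc2ccccc2)c1OC
F7 | step 6 | 2-[3,5-bis(benzyloxy)-2-methoxyphenyl]-4,4,5,5-tetramethyl-1,3,2-dioxaborolane | COc1c(B2OC(C)(C)C(C)(C)O2)cc(OCc2ccccc2)cc1OCc1ccccc1
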